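All constants are invented, and the outcome is calculated.

Into a closed, stirred vessel held at one temperature went substrate and partner, and I was to follow them through these steps:

    substrate + 2 partner → side product (k1 = 7.4 M⁻² min⁻¹)
    partner → decomposed reagent (k2 = 0.0014 min⁻¹)
    substrate + partner → target (k3 = 0.16 M⁻¹ min⁻¹)

substrate 10 mM; partner 20.0 mM; time 5.0 d

- a doubled species enters its step squared and goes two at a time
- the reaction counts as stopped when no species that holds the substrate changes by six tenths of a point or more over the second half of the time
- run time (flask): 5.0 d

* the state of affairs at 5.0 d: stopped, and by what, or still going (it is still moving / all of the substrate has reacted / the partner has run out first)
* share of the substrate used up at 5.0 d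
* target at 5.0 d, in percent of the substrate charged
* side product at 5.0 d, in percent of the substrate charged

The side step goes with the partner squared and the target step with the partner once, so the substrate cancels from their ratio: side product forms against target as c(partner) against the crossover concentration, 21.6 mM, the target constant divided by the side constant. The charge of 20.0 mM lay just below it, so the two began nearly level. I let c(partner) fall evenly from its charge to nothing as target grew, which made its mean half the charge and side product over target 0.463.

But the decay step, with a half-life of 0.34 d, is short against 5.0 d, and by decay alone c(partner) drops to 0.00419% of its charge. So I took partner loss as one exponential, with its constant reckoned at half of each charge: 0.00294 min⁻¹. Integrating the substrate's rate then gave a logarithmic fall of 1.59, so conversion 79.6%, target 54.5% and side product 25.2%. By this reckoning 20.4% of the substrate stayed behind, so I named the partner as the limiting reagent.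

The forecast said that the partner has run out first, with conversion 78%, target 53% and side product 25%, on the ground that “The side step competes about evenly at the start but fades as the partner falls”.

In the flask the partner has run out first, with 0% of its charge standing at 5.00 d, and it gave 78.0% conversion, 52.6% target and 25.3% side product. At 0.500 d that flask held 46.5% target and 14.2% of its partner charge, where a fall even with the target gives 11.7%. The flask charged with 80 mM of partner started above the crossover concentration: counting two partner spent per substrate, I put its mean while the substrate reacted near 70.0 mM, which against 21.6 mM gives 3.24, and its side product over target came to 3.17.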